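## Retrosynthetic overview

1. Kanzonol X comes from its tris-MOM ether by global acetal cleavage in the last step.
2. The key disconnection is the C3–C1' bond. It is made by an enantioselective Pd-catalysed reductive Heck (hydroarylation) of a 7-MOMO-8-prenyl-2H-chromene with a B-ring aryl bromide, which also sets (3R).
3. Chromene fragment: resorcinol → Vilsmeier formylation → selective 4-O-MOM → pyran ring closure with a vinylboron C2 unit → prenylation at C8 by directed ortho-metalation.
4. Aryl bromide fragment: resorcinol → bis-MOM ether → C2 iodination by ortho-metalation → C4 bromination → selective I/Mg exchange and prenylation.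
5. Ring order: both benzene rings come from resorcinol; the pyran ring is closed in the chromene branch before the fragment union; no ring is formed after that.

In step 9, whichever ligand enantiomer a test run shows to give the (3R) product is used.

## Route

**Step 1**
Reactants: 1 resorcinol
Product: 2 2,4-dihydroxybenzaldehyde
Conditions: POCl3, DMF, MeCN, −15 °C → rt; then H2O, 50 °C
Reagents that add atoms: DMF, CN(C)C=O (formyl carbon); water, O (carbonyl oxygen)
Why: Vilsmeier–Haack formylation attacks C4 of resorcinol (para to one OH, ortho to the other), and the iminium formed deactivates the ring against a second formylation.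

**Step 2**
Reactants: 2 2,4-dihydroxybenzaldehyde
Product: 3 2-hydroxy-4-(methoxymethoxy)benzaldehyde
Conditions: MOMCl (1.05 equiv), K2CO3, acetone, 0 °C → rt
Reagents that add atoms: MOMCl, COCCl
Why: Selective O-alkylation, because the 2-OH is tied up in a hydrogen bond to the aldehyde and only the 4-OH reacts.

**Step 3**
Reactants: 3 2-hydroxy-4-(methoxymethoxy)benzaldehyde; 4 potassium vinyltrifluoroborate
Product: 5 7-(methoxymethoxy)-2H-chromene
Conditions: Bn2NH (0.5 equiv), DMF, 80 °C
Reagents that add atoms: none (C2 and C3 come from 4)
Why: Amine-catalysed Petasis-type vinyl transfer from the phenoxide-bound borate to the iminium carbon, then loss of the amine to an o-quinone methide and oxa-6π electrocyclisation closes the pyran ring.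

**Step 4**
Reactants: 5 7-(methoxymethoxy)-2H-chromene; 6 prenyl bromide (1-bromo-3-methylbut-2-ene)
Product: 7 7-(methoxymethoxy)-8-(3-methylbut-2-en-1-yl)-2H-chromene
Conditions: n-BuLi, TMEDA, THF, −40 → 0 °C; CuBr·SMe2, −78 °C; then 6, −78 °C → rt
Reagents that add atoms: none (prenyl comes from 6)
Why: Directed ortho-metalation at C8, the only C–H flanked by both the OMOM group and the ring oxygen, followed by copper-mediated SN2 allylation.

**Step 5**
Reactants: 1 resorcinol
Product: 8 1,3-bis(methoxymethoxy)benzene
Conditions: MOMCl (2.5 equiv), i-Pr2NEt, CH2Cl2, 0 °C → rt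
Reagents that add atoms: MOMCl, COCCl
Why: Standard double phenol protection as MOM acetals, which also serve as directing groups for the next step.

**Step 6**
Reactants: 8 1,3-bis(methoxymethoxy)benzene
Product: 9 2-iodo-1,3-bis(methoxymethoxy)benzene
Conditions: n-BuLi, THF, 0 °C, 1 h; then I2, −78 °C → rt
Reagents that add atoms: iodine, II
Why: Directed ortho-metalation occurs at C2 between the two cooperating OMOM groups, and the aryllithium is trapped by iodine.

**Step 7**
Reactants: 9 2-iodo-1,3-bis(methoxymethoxy)benzene
Product: 10 1-bromo-3-iodo-2,4-bis(methoxymethoxy)benzene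
Conditions: NBS (1.05 equiv), MeCN, 0 °C → rt
Reagents that add atoms: NBS, O=C1CCC(=O)N1Br
Why: Electrophilic aromatic bromination goes to the position para to one OMOM and ortho to the other, and the product is deactivated against a second bromination.

**Step 8**
Reactants: 10 1-bromo-3-iodo-2,4-bis(methoxymethoxy)benzene; 6 prenyl bromide
Product: 11 1-bromo-2,4-bis(methoxymethoxy)-3-(3-methylbut-2-en-1-yl)benzene
Conditions: i-PrMgCl·LiCl (1.1 equiv), THF, −10 °C → rt; then CuI (10 mol%), 6, −20 °C → rt
Reagents that add atoms: none (prenyl comes from 6)
Why: Chemoselective iodine–magnesium exchange (C–I much faster than C–Br, assisted by the two flanking OMOM groups) followed by copper-catalysed SN2 allylation, with no strong base or electrophilic halogen ever meeting the prenyl group.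

**Step 9**
Reactants: 7 7-(methoxymethoxy)-8-(3-methylbut-2-en-1-yl)-2H-chromene; 11 1-bromo-2,4-bis(methoxymethoxy)-3-(3-methylbut-2-en-1-yl)benzene (1.3 equiv)
Product: 12 (3R)-3-[2,4-bis(methoxymethoxy)-3-(3-methylbut-2-en-1-yl)phenyl]-7-(methoxymethoxy)-8-(3-methylbut-2-en-1-yl)chromane
Conditions: Pd(dba)2 (5 mol%), Xyl-SDP(O) (spirobiindane bisphosphine mono-oxide, 6 mol%; enantiomer chosen for the required alkene face), HCO2Na (2 equiv, slow addition), MeOH/1,4-dioxane 1:1, 65 °C
Reagents that add atoms: none (formate supplies only H)
Why: Proposed new method: enantioselective intermolecular reductive Heck (formal anti-Markovnikov hydroarylation) of a 2H-chromene, in which oxidative addition of 11 and bromide ionisation in the protic medium give a cationic aryl-Pd held by the hemilabile chiral P,O ligand; this inserts C3=C4 syn, with aryl to C3 and Pd to benzylic C4, the ligand choosing the alkene face and so setting 3R, and because the C3–H is anti to Pd β-hydride elimination is blocked and formate (decarboxylation, C–H reductive elimination) intercepts the benzyl-Pd, while the trisubstituted prenyl alkenes do not insert; the closest known reactions are the racemic Pd oxyarylation of 2H-chromenes to pterocarpans (same regiochemistry) and asymmetric Heck and reductive Heck reactions of other cyclic or strained alkenes.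

**Step 10**
Reactants: 12 the tris-MOM isoflavan
Product: 13 kanzonol X, (3R)-3-[2,4-dihydroxy-3-(3-methylbut-2-en-1-yl)phenyl]-8-(3-methylbut-2-en-1-yl)chroman-7-ol
Conditions: HCl (1.25 M in MeOH)/THF, rt → 35 °C, monitored and stopped at full conversion
Reagents that add atoms: none
Why: Mild acid-catalysed acetal cleavage removes all three aryl MOM ethers, and the C3 stereocentre (a non-enolisable benzylic C–H) is untouched.

## Compound list

1 | resorcinol | Oc1cccc(O)c1 | starting material
2 | 2,4-dihydroxybenzaldehyde | O=Cc1ccc(O)cc1O | intermediate
3 | 2-hydroxy-4-(methoxymethoxy)benzaldehyde | COCOc1ccc(C=O)c(O)c1 | intermediate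
4 | potassium vinyltrifluoroborate | [K+].C=C[B-](F)(F)F | starting material
5 | 7-(methoxymethoxy)-2H-chromene | COCOc1ccc2C=CCOc2c1 | intermediate
6 | prenyl bromide | CC(C)=CCBr | starting material
7 | 7-(methoxymethoxy)-8-(3-methylbut-2-en-1-yl)-2H-chromene | COCOc1ccc2C=CCOc2c1CC=C(C)C | intermediate
8 | 1,3-bis(methoxymethoxy)benzene | COCOc1cccc(OCOC)c1 | intermediate
9 | 2-iodo-1,3-bis(methoxymethoxy)benzene | COCOc1cccc(OCOC)c1I | intermediate
10 | 1-bromo-3-iodo-2,4-bis(methoxymethoxy)benzene | COCOc1ccc(Br)c(OCOC)c1I | intermediate
11 | 1-bromo-2,4-bis(methoxymethoxy)-3-(3-methylbut-2-en-1-yl)benzene | COCOc1ccc(Br)c(OCOC)c1CC=C(C)C | intermediate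
12 | (3R)-3-[2,4-bis(methoxymethoxy)-3-prenylphenyl]-7-(methoxymethoxy)-8-prenylchromane | CC(C)=CCc1c(OCOC)ccc([C@@H]2COc3c(ccc(OCOC)c3CC=C(C)C)C2)c1OCOC | intermediate
13 | kanzonol X | CC(C)=CCc1c(O)ccc([C@@H]2COc3c(ccc(O)c3CC=C(C)C)C2)c1O | target

## Summary

Total steps: 10 (chromene branch, steps 1–4; aryl bromide branch, steps 5–8; union and deprotection, steps 9–10).
Longest linear sequence: 6 steps (steps 1–4, 9, 10, or equally steps 5–8, 9, 10).

Steps most likely to fail:

1. **Step 9 (proposed new reductive Heck).** Risks are hydrodehalogenation of 11, chromene isomerisation by Pd–H, isoflavene formation, and insufficient ee. Fallback with known chemistry: set C3 by auxiliary control instead. The Evans oxazolidinone imide of the B-ring arylacetic acid (made from 11) is alkylated with an A-ring benzyl bromide carrying its ortho oxygen as a TBS ether, then LiBH4 reduction, TBAF, and Mitsunobu closure of the chroman, then step 10.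
2. **Step 4 (ortho-lithiation of a 2H-chromene).** Risks are butyllithium addition to the styrenyl alkene or deprotonation at C2. Fallback: replace deprotonation by halogen–metal exchange. Start the branch from 2-iodoresorcinol (I2, NaHCO3, water on 1), carry the iodide through steps 1–3 to the 8-iodochromene, and prenylate by I/Mg exchange with copper catalysis as in step 8.
3. **Step 10 (acidic MOM removal next to two ortho-prenyl phenols).** The risk is acid-catalysed cyclisation of a prenyl group onto a neighbouring phenol to give a dimethylchroman. Fallback: build both fragments with SEM ethers in place of MOM (same directing and chelating behaviour) and cleave them with fluoride (TBAF in DMPU, or CsF in DMF, warm), which avoids acid altogether.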